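**Retrosynthetic overview**
1. Target numbering: C1(=O), C2(prenyl)2, C3(=O), C4(isobutyryl), C5(enol C–OH), C6(OH)(prenyl). This carbocycle is ring A.
2. Enabling feature: C5–C6 is an acyloin, with the C5 carbonyl/enol next to the C6 tertiary carbinol, and C6 also adjoins the C1 ketone. C6 can therefore be read as the outer carbonyl of a C1/C6 1,2-diketone and C5 as an aldehyde. These two electrophilic carbons are joined after polarity reversal of C5 by a chiral carbene (intramolecular crossed benzoin). This closes ring A and sets C6 from an achiral precursor.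
3. The C3/C4/isobutyryl β-tricarbonyl is tied up as a temporary isoxazole (ring B, whose N–O bond is not in the target). C5 becomes a non-enolisable isoxazole-4-carbaldehyde held next to the C2 arm. Quaternary C2 blocks enolisation on its side and favours closure.
4. Precursor 16 comes from a temporary δ-lactone (ring C) that tells the C5 and C1 arms apart. The sequence is double prenylation at C2, opening with homoprenylmagnesium bromide, α-hydroxylation and double oxidation.
5. Order of rings: B (step 2), C (step 4, opened in step 6), A (step 9), B opened (steps 10 and 11).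

Key step: step 9

Assumption: the enantiomer of the triazolium salt used is the one that delivers Si-face attack. The sense of induction has to be confirmed on the first run. Both antipodes of the salt are commercial.

**Step 1**
Reactants: 1 isobutyraldehyde oxime
Product: 2 N-hydroxy-2-methylpropanimidoyl chloride
Conditions: N-chlorosuccinimide, DMF, 0 °C to rt
Reagents that add atoms: N-chlorosuccinimide, O=C1CCC(=O)N1Cl
Why: Electrophilic chlorination of the aldoxime C–H is the standard hydroximoyl chloride synthesis, and no other reactive site is present.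

**Step 2**
Reactants: 2 N-hydroxy-2-methylpropanimidoyl chloride; 3 methyl acetoacetate
Product: 5 methyl 3-isopropyl-5-methylisoxazole-4-carboxylate, via 2-methylpropanenitrile oxide 4 (not isolated)
Conditions: NaOMe, MeOH, 0 °C to rt
Reagents that add atoms: none
Why: Methoxide eliminates HCl to the nitrile oxide, the acetoacetate enolate carbon attacks its carbon, and the oxime oxygen closes on the ketone with loss of water (nitrile oxide–β-keto ester condensation, a formal [3+2] cycloaddition), which fixes the 3-isopropyl/4-ester/5-methyl pattern.

**Step 3**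
Reactants: 5 methyl 3-isopropyl-5-methylisoxazole-4-carboxylate
Product: 6 (3-isopropyl-5-methylisoxazol-4-yl)methanol
Conditions: LiAlH4, THF, 0 °C
Reagents that add atoms: none
Why: LiAlH4 reduction of an isoxazole-4-carboxylate leaves the N–O bond intact at 0 °C, and doing it before a second carbonyl exists removes any later problem of telling the two arms apart.

**Step 4**
Reactants: 6 (3-isopropyl-5-methylisoxazol-4-yl)methanol
Product: 8 3-isopropyl-4,7-dihydro-6H-pyrano[3,4-d]isoxazol-6-one (δ-lactone, ring path isoxazole C4–CH2–O–C(=O)–CH2–isoxazole C5), via hydroxy acid 7 (not isolated)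
Conditions: n-BuLi (2.2 equiv), THF, −78 °C; CO2; 2 M HCl; then TsOH·H2O (cat.), toluene, 60 °C
Reagents that add atoms: carbon dioxide, O=C=O
Why: The second equivalent of n-BuLi deprotonates the C5 methyl group (lateral lithiation of a 5-methylisoxazole, far more acidic than the isopropyl methine), carboxylation gives 7, and acid closes the unstrained six-membered lactone.

**Step 5**
Reactants: 8 3-isopropyl-4,7-dihydro-6H-pyrano[3,4-d]isoxazol-6-one; 9 prenyl bromide (1-bromo-3-methylbut-2-ene, two equivalents)
Product: 11 3-isopropyl-7,7-bis(3-methylbut-2-enyl)-4,7-dihydro-6H-pyrano[3,4-d]isoxazol-6-one, via monoprenyl lactone 10 (not isolated)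
Conditions: LiN(SiMe3)2 then 9, THF, −78 to 0 °C; second cycle of LiN(SiMe3)2 then 9 in the same flask
Reagents that add atoms: none
Why: The lactone CH2 between the carbonyl and isoxazole C5 is the only acidic site, so two rounds of enolate formation and SN2 C-alkylation by the primary allylic bromide build the achiral quaternary carbon (future C2).

**Step 6**
Reactants: 11 diprenyl lactone; 12 5-bromo-2-methylpent-2-ene
Product: 14 5-[4-(hydroxymethyl)-3-isopropylisoxazol-5-yl]-2,10-dimethyl-5-(3-methylbut-2-enyl)undeca-2,9-dien-6-one, via 4-methylpent-3-enylmagnesium bromide 13 (not isolated)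
Conditions: 12, Mg, THF, rt; then 11, THF, −78 to −20 °C; aq NH4Cl
Reagents that add atoms: none
Why: In this Grignard acyl substitution on a lactone, the magnesium hemiketal persists at low temperature and the ketone released on work-up is neopentyl, so a second addition is not expected, and ring opening uncovers the carbinol of the future C5.

**Step 7**
Reactants: 14 keto alcohol
Product: 15 7-hydroxy-5-[4-(hydroxymethyl)-3-isopropylisoxazol-5-yl]-2,10-dimethyl-5-(3-methylbut-2-enyl)undeca-2,9-dien-6-one (racemic)
Conditions: KN(SiMe3)2 (2.3 equiv), THF, −78 °C; 3-phenyl-2-(phenylsulfonyl)oxaziridine, −78 °C; AcOH quench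
Reagents that add atoms: 3-phenyl-2-(phenylsulfonyl)oxaziridine, O=S(=O)(c1ccccc1)N1OC1c1ccccc1
Why: In this Davis enolate hydroxylation, the first equivalent of base takes the OH proton, the second forms the only possible enolate (the other α-carbon is quaternary), and oxygen is transferred to carbon without touching the trisubstituted alkenes; the new carbinol centre is racemic and is erased in step 8.

**Step 8**
Reactants: 15 hydroxy ketone diol
Product: 16 3-isopropyl-5-[2,10-dimethyl-5-(3-methylbut-2-enyl)-6,7-dioxoundeca-2,9-dien-5-yl]isoxazole-4-carbaldehyde (achiral)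
Conditions: Dess–Martin periodinane (2.6 equiv), CH2Cl2, 0 °C to rt; short silica plug, used at once
Reagents that add atoms: none
Why: Dess–Martin oxidation under neutral conditions takes the heteroaryl carbinol to the aldehyde and the α-ketol to the 1,2-diketone in one operation, spares the alkenes, and avoids the base that would move the β,γ-double bond into conjugation.

**Step 9**
Reactants: 16 dione aldehyde
Product: 17 (5R)-5-hydroxy-3-isopropyl-5,7,7-tris(3-methylbut-2-enyl)-1,2-benzoxazole-4,6(5H,7H)-dione
Conditions: cis-2-(pentafluorophenyl)-5a,10b-dihydro-4H,6H-indeno[2,1-b][1,2,4]triazolo[4,3-d][1,4]oxazin-2-ium tetrafluoroborate (C18H11BF9N3O, 10 mol %, whichever enantiomer gives the 5R ketol), iPr2NEt (10 mol %), 4 Å MS, toluene, Ar, 0 °C to rt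
Reagents that add atoms: none
Why: The carbene formed by deprotonating the triazolium salt adds to the only aldehyde of 16, proton transfer gives the Breslow intermediate so that the former formyl carbon (C5 of the target) acts as an acyl anion equivalent, this carbon attacks the C6 ketone carbon, and collapse releases the carbene and the α-ketol. The closest known reaction type is the catalytic enantioselective intramolecular crossed aldehyde–ketone benzoin cyclisation, which is established for keto aldehydes built on an isoxazole and for activated ketone acceptors. The one ring closed is the six-membered carbocycle, by 6-exo-trig attack on the C6 carbonyl, helped by the rigid cis placement of both arms on the isoxazole C4–C5 bond and by the gem-diprenyl (Thorpe–Ingold) effect at C2. The single new stereocentre C6 is set by the catalyst alone: the indane wall shields one face of the enaminol and the hydrogen bond from its OH to the ketone oxygen orients the acceptor so that its Si face (O > C1 > CH2) is attacked, giving (5R)-17, which has the same spatial arrangement as (6S) in the target because only the CIP ranking of the two flanking carbons changes. Site selectivity between the two ketones is needed and is secured because attack at C1 would require a strained five-membered ring fused to the isoxazole at a neopentyl carbonyl, whereas C6 is less hindered and is activated by its neighbour. Cyclisation must also outrun enolisation of the β,γ-unsaturated diketone and its cleavage by the carbene, which is addressed by a substoichiometric weak amine base, the acidic pentafluorophenyl salt and an aprotic solvent free of alcohol.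

**Step 10**
Reactants: 17 isoxazole-fused α-ketol
Product: 18 (2R)-6-(1-amino-2-methylpropylidene)-2-hydroxy-2,4,4-tris(3-methylbut-2-enyl)cyclohexane-1,3,5-trione
Conditions: Mo(CO)6 (1 equiv), MeCN/H2O 10:1, 80 °C
Reagents that add atoms: none
Why: Mo(CO)6-mediated reductive cleavage of the isoxazole N–O bond in wet acetonitrile tolerates alkenes, ketones and tertiary alcohols, and opens the temporary ring to the chelated vinylogous amide without touching the carbinol centre.

**Step 11**
Reactants: 18 enaminone
Product: 19 (6S)-5,6-dihydroxy-2,2,6-tris(3-methylbut-2-enyl)-4-(2-methylpropanoyl)cyclohex-4-ene-1,3-dione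
Conditions: 2 M aq HCl, THF, 40 °C
Reagents that add atoms: water, O
Why: In this acid hydrolysis of a vinylogous amide, O-protonation, addition of water to the iminium carbon and loss of ammonia as NH4Cl give the isobutyryl carbonyl, and the product settles as the hydrogen-bonded enol of the β-tricarbonyl with C6 unchanged.

**Compound list**
1 | isobutyraldehyde oxime | CC(C)C=NO | starting material
2 | N-hydroxy-2-methylpropanimidoyl chloride | CC(C)C(Cl)=NO | intermediate
3 | methyl acetoacetate | COC(=O)CC(C)=O | starting material
4 | 2-methylpropanenitrile oxide | CC(C)C#[N+][O-] | intermediate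
5 | methyl 3-isopropyl-5-methylisoxazole-4-carboxylate | COC(=O)c1c(C)onc1C(C)C | intermediate
6 | (3-isopropyl-5-methylisoxazol-4-yl)methanol | CC(C)c1noc(C)c1CO | intermediate
7 | 2-[4-(hydroxymethyl)-3-isopropylisoxazol-5-yl]acetic acid | CC(C)c1noc(CC(=O)O)c1CO | intermediate
8 | 3-isopropyl-4,7-dihydro-6H-pyrano[3,4-d]isoxazol-6-one | CC(C)c1noc2c1COC(=O)C2 | intermediate
9 | prenyl bromide | CC(C)=CCBr | starting material
10 | 3-isopropyl-7-(3-methylbut-2-enyl)-4,7-dihydro-6H-pyrano[3,4-d]isoxazol-6-one (racemic) | CC(C)c1noc2c1COC(=O)C2CC=C(C)C | intermediate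
11 | 3-isopropyl-7,7-bis(3-methylbut-2-enyl)-4,7-dihydro-6H-pyrano[3,4-d]isoxazol-6-one | CC(C)c1noc2c1COC(=O)C2(CC=C(C)C)CC=C(C)C | intermediate
12 | 5-bromo-2-methylpent-2-ene | CC(C)=CCCBr | starting material
13 | 4-methylpent-3-enylmagnesium bromide | CC(C)=CCC[Mg]Br | intermediate
14 | 5-[4-(hydroxymethyl)-3-isopropylisoxazol-5-yl]-2,10-dimethyl-5-(3-methylbut-2-enyl)undeca-2,9-dien-6-one | CC(C)c1noc(C(CC=C(C)C)(CC=C(C)C)C(=O)CCC=C(C)C)c1CO | intermediate
15 | 7-hydroxy derivative of 14 (racemic) | CC(C)c1noc(C(CC=C(C)C)(CC=C(C)C)C(=O)C(O)CC=C(C)C)c1CO | intermediate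
16 | 3-isopropyl-5-[2,10-dimethyl-5-(3-methylbut-2-enyl)-6,7-dioxoundeca-2,9-dien-5-yl]isoxazole-4-carbaldehyde | CC(C)c1noc(C(CC=C(C)C)(CC=C(C)C)C(=O)C(=O)CC=C(C)C)c1C=O | intermediate
17 | (5R)-5-hydroxy-3-isopropyl-5,7,7-tris(3-methylbut-2-enyl)-1,2-benzoxazole-4,6(5H,7H)-dione | CC(C)c1noc2c1C(=O)[C@@](O)(CC=C(C)C)C(=O)C2(CC=C(C)C)CC=C(C)C | intermediate
18 | (2R)-6-(1-amino-2-methylpropylidene)-2-hydroxy-2,4,4-tris(3-methylbut-2-enyl)cyclohexane-1,3,5-trione | CC(C)C(N)=C1C(=O)[C@@](O)(CC=C(C)C)C(=O)C(CC=C(C)C)(CC=C(C)C)C1=O | intermediate
19 | (6S)-5,6-dihydroxy-2,2,6-tris(3-methylbut-2-enyl)-4-(2-methylpropanoyl)cyclohex-4-ene-1,3-dione | CC(C)=CCC1(CC=C(C)C)C(=O)C(C(=O)C(C)C)=C(O)[C@@](O)(CC=C(C)C)C1=O | target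

**Total step count:** 11. **Longest linear sequence:** 11.

**Steps most likely to fail**

Step 9. Three processes are of concern:
- The amine base may enolise the diketone and move the β,γ-double bond into conjugation before cyclisation.
- The carbene may add slowly to the flanked aldehyde.
- Facial selectivity at the acceptor may be poor.

The fallback makes the same ring bond with normal polarity and sets the stereocentre afterwards. It sets out from 14 and returns at 17. Dess–Martin oxidation of 14 should give the keto aldehyde F1. LiN(SiMe3)2 in THF at −78 °C should form the only possible enolate, which closes on the aldehyde by an intramolecular aldol addition to the β-hydroxy ketone F2. A second Dess–Martin oxidation should give the cyclic β-diketone F3. Its sodium enolate would be hydroxylated with an enantiopure (8,8-dichlorocamphorylsulfonyl)oxaziridine under reagent control to give 17.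

Step 7. The alkoxide may close on the ketone to a hemiketal and hold back enolisation. The enolate may also be captured by the sulfonimine that forms during oxygen transfer. The fallback brings C6 in at the ketone oxidation level by a Corey–Seebach acyl anion. It sets out from 11 and returns at 16.
- iBu2AlH (toluene, −78 °C) should half-reduce 11 to the lactol F4.
- Commercial 1,3-dithiane is lithiated (n-BuLi) and alkylated with 9 to give 2-(3-methylbut-2-enyl)-1,3-dithiane F5.
- F5 is lithiated again and added in excess to F4, which reacts through its open hydroxy aldehyde form to give the diol F6.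
- Double Parikh–Doering oxidation (SO3·pyridine, DMSO, Et3N) should give the dithiane-masked keto aldehyde F7.
- Methylative hydrolysis (MeI, CaCO3, aq MeCN) should unmask 16.

Step 11. Hydrolysis of the chelated, hindered vinylogous amide may be sluggish. Harsher acid or heat would then invite addition of the enol oxygen to a prenyl group or acyloin ring contraction. The fallback activates the nitrogen instead of forcing the medium. It sets out from 18 and returns at 19. Boc2O with 4-(dimethylamino)pyridine in MeCN should give the N-Boc vinylogous imide F8. Its C–N bond should be cleaved by LiOH in aq THF at 0 °C through addition–elimination. Any O-carbonate formed would be removed in the same operation.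

**Further compounds**
F1 | step 9 | 3-isopropyl-5-[2,10-dimethyl-5-(3-methylbut-2-enyl)-6-oxoundeca-2,9-dien-5-yl]isoxazole-4-carbaldehyde | CC(C)c1noc(C(CC=C(C)C)(CC=C(C)C)C(=O)CCC=C(C)C)c1C=O
F2 | step 9 | 4-hydroxy-3-isopropyl-5,7,7-tris(3-methylbut-2-enyl)-5,7-dihydro-1,2-benzoxazol-6(4H)-one (diastereomer mixture) | CC(C)c1noc2c1C(O)C(CC=C(C)C)C(=O)C2(CC=C(C)C)CC=C(C)C
F3 | step 9 | 3-isopropyl-5,7,7-tris(3-methylbut-2-enyl)-1,2-benzoxazole-4,6(5H,7H)-dione | CC(C)c1noc2c1C(=O)C(CC=C(C)C)C(=O)C2(CC=C(C)C)CC=C(C)C
F4 | step 7 | 3-isopropyl-7,7-bis(3-methylbut-2-enyl)-6,7-dihydro-4H-pyrano[3,4-d]isoxazol-6-ol | CC(C)c1noc2c1COC(O)C2(CC=C(C)C)CC=C(C)C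
F5 | step 7 | 2-(3-methylbut-2-enyl)-1,3-dithiane | CC(C)=CCC1SCCCS1
F6 | step 7 | 2-[4-(hydroxymethyl)-3-isopropylisoxazol-5-yl]-5-methyl-2-(3-methylbut-2-enyl)-1-[2-(3-methylbut-2-enyl)-1,3-dithian-2-yl]hex-4-en-1-ol | CC(C)c1noc(C(CC=C(C)C)(CC=C(C)C)C(O)C2(CC=C(C)C)SCCCS2)c1CO
F7 | step 7 | 3-isopropyl-5-{5-methyl-2-(3-methylbut-2-enyl)-1-[2-(3-methylbut-2-enyl)-1,3-dithian-2-yl]-1-oxohex-4-en-2-yl}isoxazole-4-carbaldehyde | CC(C)c1noc(C(CC=C(C)C)(CC=C(C)C)C(=O)C2(CC=C(C)C)SCCCS2)c1C=O
F8 | step 11 | tert-butyl N-{1-[(3R)-3-hydroxy-3,5,5-tris(3-methylbut-2-enyl)-2,4,6-trioxocyclohexylidene]-2-methylpropyl}carbamate | CC(C)C(NC(=O)OC(C)(C)C)=C1C(=O)[C@@](O)(CC=C(C)C)C(=O)C(CC=C(C)C)(CC=C(C)C)C1=O
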